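**Plan**

- Rings: A and B are the benzene and pyran rings of the acetyl-bearing chromene (O1, C2, C3, C4, C4a–C8a); C and D are the benzene and pyran rings of the dimethoxychromene.
- Enabling feature: in ring B, C2 with its two methyl groups and O1 is the carbon of an aryl isopropyl ether short of one hydrogen, C4 holds exactly that hydrogen, and C3=C4 with the stereocentre on C3 is an aryl alkyne with a propargylic stereocentre. Ring B is therefore an isomer of an ortho-alkynyl aryl isopropyl ether.
- Cuts (retrosynthesis, in order): the tosyl O–S bond on O5; C2–C3 of ring B (the C4 hydrogen goes back to C2); C4a–C4 (aryl–alkyne); the ring C aryl–CH bond at the stereocentre; O1–C2 and C4–C4a of ring D (phenol plus prenal).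
- Forward: ring D is annulated first on a bromodimethoxyphenol. The bromide becomes an arylzinc and is joined to a racemic silyl butynyl bromide. The freed alkyne is coupled to the isopropylated, iodinated and tosylated acetophenone (ring A). Ring B closes last, then the tosylate is removed.
- Stereochemistry: the single (S) centre is set by ligand control in a nickel/pybox enantioconvergent Negishi arylation and is a spectator in every later step.

Key step: step 10

Assumption: the enantiomer of the indanyl-pybox ligand that leads to (R)-10 is used; the sense of induction is carried over from simple arylzinc reagents and must be confirmed on the first batch (the antipodal ligand is equally available).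

**Route**

Step 1
Reactants: 1 2-bromo-1,3-dimethoxybenzene
Product: 3 4-bromo-3,5-dimethoxyphenol, via pinacol arylboronate 2 (not isolated)
Conditions: [Ir(OMe)(cod)]2 (cat.), 4,4'-di-tert-butyl-2,2'-bipyridine (cat.), B2pin2, THF, 80 °C; then KHSO5 (Oxone), acetone–H2O, rt
Reagents that add atoms: potassium peroxymonosulfate, [K+].[O-]S(=O)(=O)OO (phenol oxygen of 3); bis(pinacolato)diboron, CC1(C)OB(OC1(C)C)B1OC(C)(C)C(C)(C)O1 (boryl group of 2)
Why: Iridium-catalysed C–H borylation is sterically controlled and should take the only C–H without an ortho substituent (para to bromine), and oxidation of the C–B bond in the same flask gives the phenol with the aryl bromide untouched.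

Step 2
Reactants: 3 4-bromo-3,5-dimethoxyphenol; 4 3-methylbut-2-enal (prenal)
Product: 5 6-bromo-5,7-dimethoxy-2,2-dimethyl-2H-chromene
Conditions: PhB(OH)2, AcOH (cat.), toluene, reflux (Dean–Stark)
Reagents that add atoms: none
Why: Boronic acid-templated ortho condensation of the phenol with the enal gives an ortho-quinone methide that closes ring D by oxa-6π electrocyclisation; the two ortho positions are equivalent and bromine blocks the para position, so only one chromene can form.

Step 3
Reactants: 6 racemic 4-(trimethylsilyl)but-3-yn-2-ol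
Product: 7 racemic (3-bromobut-1-yn-1-yl)trimethylsilane
Conditions: CBr4, PPh3, CH2Cl2, 0 °C
Reagents that add atoms: carbon tetrabromide, BrC(Br)(Br)Br
Why: Appel bromination of a secondary propargylic alcohol is routine, and the silyl group prevents reaction at the alkyne terminus; the racemate is what the next step requires.

Step 4
Reactants: 5 6-bromo-5,7-dimethoxy-2,2-dimethyl-2H-chromene; 7 racemic (3-bromobut-1-yn-1-yl)trimethylsilane
Product: 10 [(3R)-3-(5,7-dimethoxy-2,2-dimethyl-2H-chromen-6-yl)but-1-yn-1-yl]trimethylsilane, via aryllithium 8 (not isolated), via arylzinc iodide 9 (not isolated)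
Conditions: t-BuLi (2 equiv), THF, –78 °C; ZnI2, –78 °C to rt; then 7, NiCl2·glyme (cat.), indanyl-pybox (cat.), glyme, –20 °C
Reagents that add atoms: tert-butyllithium, [Li]C(C)(C)C (lithium of 8); zinc iodide, I[Zn]I (zinc and iodine of 9)
Why: Bromine–lithium exchange and transmetalation give the arylzinc, which enters a nickel/pybox enantioconvergent Negishi coupling in which both enantiomers of 7 pass through one propargylic radical and the chiral aryl-nickel complex alone fixes the new centre; it is (R) here only because silicon outranks the aryl oxygens, and has the spatial arrangement of the (S) centre of the target.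

Step 5
Reactants: 10 [(3R)-3-(5,7-dimethoxy-2,2-dimethyl-2H-chromen-6-yl)but-1-yn-1-yl]trimethylsilane
Product: 11 6-[(2S)-but-3-yn-2-yl]-5,7-dimethoxy-2,2-dimethyl-2H-chromene
Conditions: K2CO3 (cat.), MeOH, 0 °C to rt
Reagents that add atoms: none
Why: Methanolysis of the C(sp)–Si bond is mild, and carbonate in methanol is too weak a base to isomerise the alkyne to an allene, so the stereocentre is kept (descriptor now (S) by priority change only).

Step 6
Reactants: 12 1-(2,4-dihydroxy-6-methoxyphenyl)ethanone (2',4'-dihydroxy-6'-methoxyacetophenone)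
Product: 13 1-(2-hydroxy-4-isopropoxy-6-methoxyphenyl)ethanone
Conditions: 2-bromopropane, K2CO3, DMF, 60 °C
Reagents that add atoms: 2-bromopropane, CC(C)Br
Why: Williamson etherification takes the more acidic, non-chelated 4-hydroxyl, while the 2-hydroxyl is held in a hydrogen bond to the acetyl group.

Step 7
Reactants: 13 1-(2-hydroxy-4-isopropoxy-6-methoxyphenyl)ethanone
Product: 14 1-(2-hydroxy-3-iodo-4-isopropoxy-6-methoxyphenyl)ethanone
Conditions: BnMe3N+ ICl2–, NaHCO3, CH2Cl2–MeOH, rt
Reagents that add atoms: benzyltrimethylammonium dichloroiodate, C[N+](C)(C)Cc1ccccc1.Cl[I-]Cl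
Why: Electrophilic aromatic iodination with dichloroiodate should go ortho to the free chelated phenol (C3'), as is usual for 2-hydroxy-4,6-dialkoxyacetophenones, and the buffer prevents acid-induced loss of the isopropyl group.

Step 8
Reactants: 14 1-(2-hydroxy-3-iodo-4-isopropoxy-6-methoxyphenyl)ethanone
Product: 15 2-acetyl-6-iodo-3-methoxy-5-(propan-2-yloxy)phenyl 4-methylbenzenesulfonate
Conditions: TsCl, K2CO3, acetone, reflux
Reagents that add atoms: 4-methylbenzenesulfonyl chloride, Cc1ccc(cc1)S(Cl)(=O)=O
Why: O-Sulfonylation of the phenoxide is routine even for a chelated, flanked phenol, and it turns this oxygen into a non-nucleophilic group before any alkyne is present.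

Step 9
Reactants: 15 2-acetyl-6-iodo-3-methoxy-5-(propan-2-yloxy)phenyl 4-methylbenzenesulfonate; 11 6-[(2S)-but-3-yn-2-yl]-5,7-dimethoxy-2,2-dimethyl-2H-chromene
Product: 16 2-acetyl-6-[(3S)-3-(5,7-dimethoxy-2,2-dimethyl-2H-chromen-6-yl)but-1-yn-1-yl]-3-methoxy-5-(propan-2-yloxy)phenyl 4-methylbenzenesulfonate
Conditions: Pd(PPh3)2Cl2 (cat.), CuI (cat.), Et3N, THF, 50 °C, degassed
Reagents that add atoms: none
Why: In this Sonogashira coupling zerovalent palladium inserts only into the C–I bond (the aryl tosylate is inert to this catalyst), and triethylamine cannot deprotonate the propargylic C–H, so the stereocentre is retained.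

Step 10
Reactants: 16 2-acetyl-6-[(3S)-3-(5,7-dimethoxy-2,2-dimethyl-2H-chromen-6-yl)but-1-yn-1-yl]-3-methoxy-5-(propan-2-yloxy)phenyl 4-methylbenzenesulfonate
Product: 17 6-acetyl-3-[(1S)-1-(5,7-dimethoxy-2,2-dimethyl-2H-chromen-6-yl)ethyl]-7-methoxy-2,2-dimethyl-2H-chromen-5-yl 4-methylbenzenesulfonate
Conditions: [(XPhos)Au(NCMe)]SbF6 (5 mol%), 2,6-di-tert-butyl-4-methylpyridine (10 mol%), CH3NO2, 80–100 °C
Reagents that add atoms: none
Why: Proposed new method: the cationic monovalent gold centre binds the C3≡C4 alkyne and slips toward C3, so that positive charge builds at C4 next to the isopropoxy/methoxy-substituted ring A; the tertiary C–H of the isopropyl ether then delivers hydride to C4 through a six-membered transition state (1,5-hydride shift, anti to gold), leaving an aryl oxocarbenium ion O1=C2 and a C3 vinyl-gold that, after rotation about C4a–C4, attacks C2 with loss of the gold cation to form C2–C3. The closest known reaction types are the gold- or platinum-catalysed 1,5-hydride shift/cyclisation in which an ether α-C–H bond adds across a tethered alkyne, and the Lewis-acid internal-redox closure of ortho-vinyl aryl ethers to chromans; an unactivated internal aryl alkyne fed by a plain aryl isopropyl ether has not been shown. Pyran ring B closes 6-endo-trig, the vinyl-gold carbon C3 adding to the endocyclic O1=C2 oxocarbenium bond. No stereocentre is formed, and the (S) centre beside the alkyne is carried through because the process is an isomerisation that does not pass through an allene. The step needs chemoselectivity for hydride transfer over addition of the ether oxygen to the alkyne (five-membered ring with loss of propene) and over reversible addition of the ring C methoxy oxygens; the hydridic tertiary C–H, the electron-poor tosylate on the second ortho oxygen, a non-nucleophilic SbF6 counter-ion that cannot dealkylate an oxonium adduct, and a hindered pyridine that keeps acid away from the ring D alkene are meant to secure it.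

Step 11
Reactants: 17 6-acetyl-3-[(1S)-1-(5,7-dimethoxy-2,2-dimethyl-2H-chromen-6-yl)ethyl]-7-methoxy-2,2-dimethyl-2H-chromen-5-yl 4-methylbenzenesulfonate
Product: 18 1-{3-[(1S)-1-(5,7-dimethoxy-2,2-dimethyl-2H-chromen-6-yl)ethyl]-5-hydroxy-7-methoxy-2,2-dimethyl-2H-chromen-6-yl}ethan-1-one (CNP0303487.1)
Conditions: KOH, MeOH–THF–H2O, 60 °C; then aq. NH4Cl
Reagents that add atoms: none
Why: Hydroxide cleaves the S–O bond of the aryl sulfonate, helped by the acetyl-stabilised phenoxide leaving group, and the doubly allylic/benzylic C–H at the stereocentre is far too weakly acidic to epimerise under these conditions.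

**Compound list**

1 | 2-bromo-1,3-dimethoxybenzene | COc1cccc(OC)c1Br | starting material
2 | 2-(4-bromo-3,5-dimethoxyphenyl)-4,4,5,5-tetramethyl-1,3,2-dioxaborolane | COc1cc(B2OC(C)(C)C(C)(C)O2)cc(OC)c1Br | intermediate
3 | 4-bromo-3,5-dimethoxyphenol | COc1cc(O)cc(OC)c1Br | intermediate
4 | 3-methylbut-2-enal | CC(C)=CC=O | starting material
5 | 6-bromo-5,7-dimethoxy-2,2-dimethyl-2H-chromene | COc1cc2OC(C)(C)C=Cc2c(OC)c1Br | intermediate
6 | racemic 4-(trimethylsilyl)but-3-yn-2-ol | CC(O)C#C[Si](C)(C)C | starting material
7 | racemic (3-bromobut-1-yn-1-yl)trimethylsilane | CC(Br)C#C[Si](C)(C)C | intermediate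
8 | (5,7-dimethoxy-2,2-dimethyl-2H-chromen-6-yl)lithium | COc1cc2OC(C)(C)C=Cc2c(OC)c1[Li] | intermediate
9 | (5,7-dimethoxy-2,2-dimethyl-2H-chromen-6-yl)zinc iodide | COc1cc2OC(C)(C)C=Cc2c(OC)c1[Zn]I | intermediate
10 | [(3R)-3-(5,7-dimethoxy-2,2-dimethyl-2H-chromen-6-yl)but-1-yn-1-yl]trimethylsilane | C[Si](C)(C)C#C[C@H](C)c1c(OC)cc2c(c1OC)C=CC(C)(C)O2 | intermediate
11 | 6-[(2S)-but-3-yn-2-yl]-5,7-dimethoxy-2,2-dimethyl-2H-chromene | C#C[C@H](C)c1c(OC)cc2c(c1OC)C=CC(C)(C)O2 | intermediate
12 | 1-(2,4-dihydroxy-6-methoxyphenyl)ethanone | CC(=O)c1c(O)cc(O)cc1OC | starting material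
13 | 1-(2-hydroxy-4-isopropoxy-6-methoxyphenyl)ethanone | CC(=O)c1c(O)cc(OC(C)C)cc1OC | intermediate
14 | 1-(2-hydroxy-3-iodo-4-isopropoxy-6-methoxyphenyl)ethanone | CC(=O)c1c(O)c(I)c(OC(C)C)cc1OC | intermediate
15 | 2-acetyl-6-iodo-3-methoxy-5-(propan-2-yloxy)phenyl 4-methylbenzenesulfonate | CC(=O)c1c(OS(=O)(=O)c2ccc(C)cc2)c(I)c(OC(C)C)cc1OC | intermediate
16 | 2-acetyl-6-[(3S)-3-(5,7-dimethoxy-2,2-dimethyl-2H-chromen-6-yl)but-1-yn-1-yl]-3-methoxy-5-(propan-2-yloxy)phenyl 4-methylbenzenesulfonate | COc1cc(OC(C)C)c(C#C[C@H](C)c2c(OC)cc3c(c2OC)C=CC(C)(C)O3)c(OS(=O)(=O)c2ccc(C)cc2)c1C(C)=O | intermediate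
17 | 6-acetyl-3-[(1S)-1-(5,7-dimethoxy-2,2-dimethyl-2H-chromen-6-yl)ethyl]-7-methoxy-2,2-dimethyl-2H-chromen-5-yl 4-methylbenzenesulfonate | COc1cc2c(c(OS(=O)(=O)c3ccc(C)cc3)c1C(C)=O)C=C([C@H](C)c1c(OC)cc3c(c1OC)C=CC(C)(C)O3)C(C)(C)O2 | intermediate
18 | 1-{3-[(1S)-1-(5,7-dimethoxy-2,2-dimethyl-2H-chromen-6-yl)ethyl]-5-hydroxy-7-methoxy-2,2-dimethyl-2H-chromen-6-yl}ethan-1-one | COc1cc2c(c(O)c1C(C)=O)C=C([C@H](C)c1c(OC)cc3c(c1OC)C=CC(C)(C)O3)C(C)(C)O2 | target

**Step count**

Total: 11 steps.
Longest linear sequence: 7 steps (steps 1, 2, 4, 5, 9, 10, 11; from 1 to 18).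

**Steps most likely to fail**

Step 10 (key step).
- What may go wrong: hydride transfer to the internal alkyne may be slower than addition of the ether oxygen followed by loss of propene, or may not set in below temperatures at which the ring D alkene degrades.
- Fallback (known chemistry; ring B is closed through O1–C2 by an oxa-6π route instead of through C2–C3): it sets out from silyl alkyne 10 and acetophenone 12 and returns to the route at target 18.
- Titanium-mediated reductive coupling of 10 with acetone (Ti(OiPr)4, i-PrMgCl, Et2O, –78 to –50 °C, then acetone) should join the acetone carbon to the alkyne carbon remote from silicon and give the vinylsilane (3E)-3-[(1R)-1-(5,7-dimethoxy-2,2-dimethyl-2H-chromen-6-yl)ethyl]-2-methyl-4-(trimethylsilyl)but-3-en-2-ol F1.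
- Protodesilylation (TBAF, DMSO, 80 °C) should give the tertiary allylic alcohol 3-[(1S)-1-(5,7-dimethoxy-2,2-dimethyl-2H-chromen-6-yl)ethyl]-2-methylbut-3-en-2-ol F2.
- Babler–Dauben oxidative transposition (pyridinium chlorochromate, [C5H5NH][CrO3Cl], CH2Cl2, rt) should give the enal 2-[(1R)-1-(5,7-dimethoxy-2,2-dimethyl-2H-chromen-6-yl)ethyl]-3-methylbut-2-enal F3.
- Condensation of F3 with 12 (ethylenediammonium diacetate, toluene, reflux) should build ring B by C-alkylation between the two hydroxyls, ortho-quinone methide formation and electrocyclisation onto the non-chelated oxygen, giving 18 directly.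
- The descriptors of F1 to F3 alternate only through priority changes; the spatial arrangement is that of 18. The C–H at the stereocentre is not acidified by the enal or its iminium ion. Regioisomeric chromenes would have to be separated.

Step 4.
- What may go wrong: the doubly ortho-substituted arylzinc may transfer its aryl group to nickel too slowly, so that the propargylic radical dimerises or is reduced and the coupling stalls or loses enantiocontrol.
- Fallback (reagent-controlled stereocentre, no nickel): it sets out from bromide 5 and returns at alkyne 11.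
- Bromine–lithium exchange on 5 (t-BuLi, THF, –78 °C) and quench with 2-isopropoxy-4,4,5,5-tetramethyl-1,3,2-dioxaborolane should give the boronic ester 2-(5,7-dimethoxy-2,2-dimethyl-2H-chromen-6-yl)-4,4,5,5-tetramethyl-1,3,2-dioxaborolane F4.
- Lithiation–borylation with ethyl N,N-diisopropylcarbamate (s-BuLi with the sparteine enantiomer that leads to the (R)-boronate, Et2O, –78 °C; then F4; then MgBr2·OEt2, reflux) should give, by stereospecific 1,2-aryl migration, 2-[(1R)-1-(5,7-dimethoxy-2,2-dimethyl-2H-chromen-6-yl)ethyl]-4,4,5,5-tetramethyl-1,3,2-dioxaborolane F5.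
- Zweifel-type olefination with 1-lithiovinyl N,N-diisopropylcarbamate, then I2 and NaOMe, should give with retention (3R)-3-(5,7-dimethoxy-2,2-dimethyl-2H-chromen-6-yl)but-1-en-2-yl N,N-di(propan-2-yl)carbamate F6.
- Elimination of the carbamate with LDA (THF, –78 °C to rt) should then give 11.

Step 7.
- What may go wrong: attack of the iodinating agent para to the free hydroxyl (C5') may compete with the wanted ortho attack at C3', or a second iodination may follow.
- Fallback (halogenation before alkylation, so that a different element controls the site): it sets out from 12 and returns at 14.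
- Iodination of 12 itself (I2, HIO3, aqueous EtOH, rt) should take the position between the two free hydroxyls, the most activated one, and give 1-(2,4-dihydroxy-3-iodo-6-methoxyphenyl)ethanone F7.
- Mitsunobu etherification (propan-2-ol, PPh3, diisopropyl azodicarboxylate, THF, 0 °C to rt) should then alkylate only the more acidic, non-chelated 4-hydroxyl and give 14.

**Further compounds**

F1 | step 10 | (3E)-3-[(1R)-1-(5,7-dimethoxy-2,2-dimethyl-2H-chromen-6-yl)ethyl]-2-methyl-4-(trimethylsilyl)but-3-en-2-ol | CC(C)(O)/C(=C/[Si](C)(C)C)[C@H](C)c1c(OC)cc2c(c1OC)C=CC(C)(C)O2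
F2 | step 10 | 3-[(1S)-1-(5,7-dimethoxy-2,2-dimethyl-2H-chromen-6-yl)ethyl]-2-methylbut-3-en-2-ol | CC(C)(O)C(=C)[C@H](C)c1c(OC)cc2c(c1OC)C=CC(C)(C)O2
F3 | step 10 | 2-[(1R)-1-(5,7-dimethoxy-2,2-dimethyl-2H-chromen-6-yl)ethyl]-3-methylbut-2-enal | CC(C)=C(C=O)[C@H](C)c1c(OC)cc2c(c1OC)C=CC(C)(C)O2
F4 | step 4 | 2-(5,7-dimethoxy-2,2-dimethyl-2H-chromen-6-yl)-4,4,5,5-tetramethyl-1,3,2-dioxaborolane | COc1cc2OC(C)(C)C=Cc2c(OC)c1B1OC(C)(C)C(C)(C)O1
F5 | step 4 | 2-[(1R)-1-(5,7-dimethoxy-2,2-dimethyl-2H-chromen-6-yl)ethyl]-4,4,5,5-tetramethyl-1,3,2-dioxaborolane | CC1(C)OB(OC1(C)C)[C@H](C)c1c(OC)cc2c(c1OC)C=CC(C)(C)O2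
F6 | step 4 | (3R)-3-(5,7-dimethoxy-2,2-dimethyl-2H-chromen-6-yl)but-1-en-2-yl N,N-di(propan-2-yl)carbamate | C=C(OC(=O)N(C(C)C)C(C)C)[C@H](C)c1c(OC)cc2c(c1OC)C=CC(C)(C)O2
F7 | step 7 | 1-(2,4-dihydroxy-3-iodo-6-methoxyphenyl)ethanone | CC(=O)c1c(O)c(I)c(O)cc1OC
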